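The data are calculated for substances that don't exist; noise was put on by code.

The target is the reading to distrust: it does not stay. You see this in the alder run, where it goes from 60% at 0.833 d to 40% at 10.0 d while the electrophile keeps falling.

| setting | birch | larch | alder | teal | violet |
|---|---|---|---|---|---|
| electrophile | 20 mM | 20 mM | 20 mM | 20 mM | 20 mM |
| nucleophile | 16 mM | 22 mM | 24 mM | 18.0 mM | 27.0 mM |
| remark | run made earlier | run made earlier | run made earlier |  |  |
| time |  |  |  | 10 d | 10 d |

| run | time / d | electrophile / % | target / % |
|---|---|---|---|
| birch | 2.08 | 49 | 41 |
| birch | 4.00 | 44 | 38 |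
| birch | 6.00 | 37 | 33 |
| birch | 8.00 | 36 | 25 |
| birch | 10.0 | 35 | 26 |
| larch | 0.833 | 39 | 59 |
| larch | 1.67 | 33 | 55 |
| larch | 3.00 | 29 | 50 |
| larch | 5.00 | 26 | 45 |
| larch | 10.0 | 16 | 32 |
| alder | 0.833 | 34 | 60 |
| alder | 1.67 | 28 | 58 |
| alder | 3.00 | 26 | 56 |
| alder | 5.00 | 20 | 48 |
| alder | 10.0 | 11 | 40 |

(readings scatter by 1.5 percentage points)

- a reading or a percentage of target counts all its forms, free or not

- part of the electrophile that has reacted at the end, teal
- part of the electrophile that has reacted at the end, violet
- what raising the concentration of nucleophile from its lowest to its highest value here does to the part of the electrophile that has reacted (changes below 5 percentage points count as none) (it rises / it falls / no change)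

1. Put everything in mM. Add the electrophile reacted to the target, then subtract the nucleophile charged. In alder this gives 1.20 mM at the first reading and 1.80 mM at the last, although the target fell by 4.00 mM between them.

2. At 10.0 d, birch gives 2.20 mM and larch 1.20 mM. Their mean with alder, 1.73 mM, is the surplus: electrophile reacted plus target, less nucleophile charged. It is a reading and carries the scatter.

3. My reading of it: each electrophile reacted costs one nucleophile, and each target still standing holds a second. As the target drains, that second nucleophile goes to more electrophile. So you ask what stands at the end, then how far the drain has come: electrophile reacted = nucleophile charged + surplus − target, all in mM.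

4. Interpolating the target at 10 d gives 28.0% for teal. Extrapolating gives 52.0% for violet, which is the weaker figure.

5. My reckoning is then 70.7% reacted in teal and 91.7% in violet, a rise of 21 percentage points.

The forecast differs slightly: 73% (67% to 78%) for teal, 93% (88% to 97%) for violet, and it rises. It came from the electrophile readings directly: “I don't trust a single mechanism and will interpolate empirically”.

The flask gives 73.9% for teal and 95.5% for violet, so it rises, by 22 points.

    acid set free + target → side product (k = 2.50 L mol⁻¹ h⁻¹)
    crystals ⇌ target, rate k2*(cs2 - [target]) while solid is left; crystals form when [target] > cs2 (solubility = 17.0 mM, k = 2.20 h⁻¹)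
    nucleophile + acid set free ⇌ protonated nucleophile, settled at all times (K = 61000 L mol⁻¹)
    electrophile + nucleophile → acid set free + target (k = 78.0 L mol⁻¹ h⁻¹)

Teal's surplus at 10.0 d comes to 1.90 mM, with the acid set free at 1.93 mM. Now take violet's recipe with 34 mM of electrophile, which is 0.794 equiv of nucleophile. Its simulated target is 17.2%, so the same reckoning gives 67.3% reacted, and that flask gives 69.7%. Nucleophile is the limiting reagent there, with 0.078% of its charge left unbound.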